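**Retrosynthetic overview**
- Last bond: the ester C–O. The epoxyquinol diol opens 3-hydroxy-3-methylglutaric anhydride under cinchona-thiourea control, which sets the side-chain carbinol.
- The diol comes from an epoxy-enedione by hydroxyl-directed reduction; the enedione comes from a quinone monoketal epoxide made by tartrate-mediated nucleophilic epoxidation (sets both oxirane carbons).
- Key C–C bond: ring carbon–CH2OH. The β-bromo carbon of the dienone (an acceptor) is coupled with Bu3SnCH2OH, a hydroxymethyl-anion equivalent (Stille); the new hydroxyl then directs the epoxidation.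
- The bromodienone comes from PhI(OAc)2/MeOH dearomatization of 5-bromo-2-farnesyl-4-methoxyphenol, made by ortho-C-farnesylation of 3-bromo-4-methoxyphenol.
- Ring order: the carbocycle is taken from the arene; the oxirane is the only ring formed (step 4).

Farnesyl = (2E,6E)-3,7,11-trimethyldodeca-2,6,10-trien-1-yl throughout.
Assumption: the sense of induction in the two reagent-controlled steps (4 and 7) is taken as written; if a first run shows the opposite sense, D-(−)-diisopropyl tartrate or the quinine-derived pseudo-enantiomeric thiourea is used with no other change.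

**Step 1**
Reactants: 1 3-bromo-4-methoxyphenol; 2 (2E,6E)-farnesyl bromide
Product: 4 5-bromo-4-methoxy-2-[(2E,6E)-farnesyl]phenol, via sodium 3-bromo-4-methoxyphenoxide 3 (not isolated)
Conditions: NaH (1.05 equiv), toluene, 0 °C, 30 min; then 2 (0.9 equiv), 0 °C to rt, 16 h
Reagents that add atoms: none
Why: Ortho-C-alkylation of a sodium phenoxide in a non-polar solvent (Claisen-type C-allylation): the tight ion pair shields oxygen, SN2 attack at the primary allylic bromide keeps the 2E geometry, and the ortho carbon para to bromine is the only unhindered one; no stereocenter is formed.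

**Step 2**
Reactants: 4 5-bromo-4-methoxy-2-[(2E,6E)-farnesyl]phenol
Product: 5 5-bromo-4,4-dimethoxy-2-[(2E,6E)-farnesyl]cyclohexa-2,5-dien-1-one
Conditions: PhI(OAc)2 (1.1 equiv), MeOH, 0 °C, 20 min
Reagents that add atoms: methanol, CO
Why: Oxidative dearomatization of a p-methoxyphenol with a trivalent iodine reagent: the aryloxyiodane collapses to a phenoxenium-type species that methanol traps at the para carbon to give the p-quinone monoketal, the isolated trisubstituted alkenes being inert at 0 °C; no stereocenter is formed.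

**Step 3 (key step)**
Reactants: 5 5-bromo-4,4-dimethoxy-2-[(2E,6E)-farnesyl]cyclohexa-2,5-dien-1-one; 6 (tributylstannyl)methanol
Product: 7 5-(hydroxymethyl)-4,4-dimethoxy-2-[(2E,6E)-farnesyl]cyclohexa-2,5-dien-1-one
Conditions: 6 (1.5 equiv), Pd(PPh3)4 (10 mol %), degassed 1,4-dioxane, 85 °C, 6 h
Reagents that add atoms: none
Why: Stille cross-coupling with Bu3SnCH2OH as a hydroxymethyl-anion (d1) equivalent: the β-bromo enone carbon (an acceptor, a vinylogous acyl bromide) adds quickly to zerovalent palladium and is joined to a formaldehyde-level carbon that is also an acceptor in its normal polarity, the α-oxygen favouring transfer of the CH2OH group over butyl; no stereocenter is formed.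

**Step 4**
Reactants: 7 5-(hydroxymethyl)-4,4-dimethoxy-2-[(2E,6E)-farnesyl]cyclohexa-2,5-dien-1-one
Product: 9 (1R,6S)-4-(hydroxymethyl)-5,5-dimethoxy-1-[(2E,6E)-farnesyl]-7-oxabicyclo[4.1.0]hept-3-en-2-one, via dienone sodium alkoxide 8 (not isolated)
Conditions: Ph3COOH (1.5 equiv), NaN(SiMe3)2 (2.5 equiv), L-(+)-diisopropyl tartrate (1.3 equiv), toluene, −40 °C, 48 h; aq. NH4Cl quench
Reagents that add atoms: trityl hydroperoxide, OOC(c1ccccc1)(c1ccccc1)c1ccccc1
Why: Tartrate-mediated, hydroxyl-directed nucleophilic (Weitz–Scheffer) epoxidation: alkoxide 8 sits in a chiral sodium tartrate/trityl peroxide aggregate that delivers the peroxide to C3 (the unsubstituted β-carbon of the α-farnesyl enone) on one face, enolate ring closure then gives the cis-fused oxirane and sets C1 (R) and C6 (S), while the β,β-disubstituted C5=C6 enone is not attacked.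

**Step 5**
Reactants: 9 (1R,6S)-4-(hydroxymethyl)-5,5-dimethoxy-1-[(2E,6E)-farnesyl]-7-oxabicyclo[4.1.0]hept-3-en-2-one
Product: 10 (1R,6S)-4-(hydroxymethyl)-1-[(2E,6E)-farnesyl]-7-oxabicyclo[4.1.0]hept-3-ene-2,5-dione
Conditions: 48% aq. HF, MeCN, 0 °C to rt, 2 h
Reagents that add atoms: water, O
Why: Acid-catalysed ketal hydrolysis: the dimethyl ketal ionizes to an oxocarbenium ion that water traps, while the oxirane (deactivated by the adjacent carbonyl), the allylic alcohol and the trisubstituted alkenes survive cold dilute HF; the two stereocenters are untouched.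

**Step 6**
Reactants: 10 (1R,6S)-4-(hydroxymethyl)-1-[(2E,6E)-farnesyl]-7-oxabicyclo[4.1.0]hept-3-ene-2,5-dione
Product: 12 (1R,5R,6R)-5-hydroxy-4-(hydroxymethyl)-1-[(2E,6E)-farnesyl]-7-oxabicyclo[4.1.0]hept-3-en-2-one, via sodium alkoxydiacetoxyborohydride 11 (not isolated)
Conditions: NaBH(OAc)3 (1.5 equiv), MeCN/AcOH (2:1), −30 °C, 3 h; aqueous work-up
Reagents that add atoms: none
Why: Hydroxyl-directed (Saksena–Evans type) triacetoxyborohydride reduction: the primary alcohol exchanges onto boron to give 11, which delivers hydride through a six-membered transition state only to the neighbouring C5 ketone (the C2 ketone is out of reach and inert to the free reagent), and hydride enters anti to the oxirane C–O bond, setting C5 (R) with the hydroxyl cis to the epoxide.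

**Step 7**
Reactants: 12 (1R,5R,6R)-5-hydroxy-4-(hydroxymethyl)-1-[(2E,6E)-farnesyl]-7-oxabicyclo[4.1.0]hept-3-en-2-one; 13 3-hydroxy-3-methylglutaric anhydride
Product: 14 (3S)-3-hydroxy-5-{[(1R,5R,6R)-5-hydroxy-2-oxo-1-[(2E,6E)-farnesyl]-7-oxabicyclo[4.1.0]hept-3-en-4-yl]methoxy}-3-methyl-5-oxopentanoic acid
Conditions: 13 (1.3 equiv), 9-amino(9-deoxy)epi-quinidine 3,5-bis(trifluoromethyl)phenyl thiourea (20 mol %), MTBE, −20 °C, 48 h; dilute citric acid wash
Reagents that add atoms: none
Why: Proposed new method: catalyst-controlled enantiotopic-carbonyl-selective opening of the prochiral anhydride 13 by the primary hydroxyl of 12 (closest known reaction type: cinchona thiourea-catalysed alcoholytic desymmetrization of 3-substituted glutaric anhydrides); the quinuclidine nitrogen activates the unhindered primary alcohol by general-base catalysis while the thiourea binds one of the two enantiotopic carbonyls, so the catalyst and not the remote ring stereocenters sets the new (S) carbinol center, and the hindered secondary and tertiary hydroxyls do not react.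

**Compound list**
1 | 3-bromo-4-methoxyphenol | COc1ccc(O)cc1Br | starting material
2 | (2E,6E)-farnesyl bromide | CC(C)=CCC/C(C)=C/CC/C(C)=C/CBr | starting material
3 | sodium 3-bromo-4-methoxyphenoxide (not isolated) | COc1ccc([O-])cc1Br.[Na+] | intermediate
4 | 5-bromo-4-methoxy-2-[(2E,6E)-farnesyl]phenol | CC(C)=CCC/C(C)=C/CC/C(C)=C/Cc1cc(OC)c(Br)cc1O | intermediate
5 | 5-bromo-4,4-dimethoxy-2-[(2E,6E)-farnesyl]cyclohexa-2,5-dien-1-one | CC(C)=CCC/C(C)=C/CC/C(C)=C/CC1=CC(OC)(OC)C(Br)=CC1=O | intermediate
6 | (tributylstannyl)methanol | CCCC[Sn](CCCC)(CCCC)CO | starting material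
7 | 5-(hydroxymethyl)-4,4-dimethoxy-2-[(2E,6E)-farnesyl]cyclohexa-2,5-dien-1-one | CC(C)=CCC/C(C)=C/CC/C(C)=C/CC1=CC(OC)(OC)C(CO)=CC1=O | intermediate
8 | sodium alkoxide of 7 at the primary hydroxyl (not isolated) | CC(C)=CCC/C(C)=C/CC/C(C)=C/CC1=CC(OC)(OC)C(C[O-])=CC1=O.[Na+] | intermediate
9 | (1R,6S)-4-(hydroxymethyl)-5,5-dimethoxy-1-[(2E,6E)-farnesyl]-7-oxabicyclo[4.1.0]hept-3-en-2-one | CC(C)=CCC/C(C)=C/CC/C(C)=C/C[C@@]12O[C@@H]1C(OC)(OC)C(CO)=CC2=O | intermediate
10 | (1R,6S)-4-(hydroxymethyl)-1-[(2E,6E)-farnesyl]-7-oxabicyclo[4.1.0]hept-3-ene-2,5-dione | CC(C)=CCC/C(C)=C/CC/C(C)=C/C[C@@]12O[C@@H]1C(=O)C(CO)=CC2=O | intermediate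
11 | sodium diacetoxy(hydrido)borate of 10 bound through the primary oxygen (not isolated) | CC(C)=CCC/C(C)=C/CC/C(C)=C/C[C@@]12O[C@@H]1C(=O)C(CO[BH-](OC(C)=O)OC(C)=O)=CC2=O.[Na+] | intermediate
12 | (1R,5R,6R)-5-hydroxy-4-(hydroxymethyl)-1-[(2E,6E)-farnesyl]-7-oxabicyclo[4.1.0]hept-3-en-2-one | CC(C)=CCC/C(C)=C/CC/C(C)=C/C[C@@]12O[C@@H]1[C@H](O)C(CO)=CC2=O | intermediate
13 | 3-hydroxy-3-methylglutaric anhydride (4-hydroxy-4-methyloxane-2,6-dione) | CC1(O)CC(=O)OC(=O)C1 | starting material
14 | (3S)-3-hydroxy-5-{[(1R,5R,6R)-5-hydroxy-2-oxo-1-[(2E,6E)-farnesyl]-7-oxabicyclo[4.1.0]hept-3-en-4-yl]methoxy}-3-methyl-5-oxopentanoic acid | CC(C)=CCC/C(C)=C/CC/C(C)=C/C[C@@]12O[C@@H]1[C@H](O)C(COC(=O)C[C@@](C)(O)CC(=O)O)=CC2=O | target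

**Totals and risks**
Total step count: 7. Longest linear sequence: 7 steps (1 to 14).

Steps most likely to fail:

- **Step 3 (Stille hydroxymethylation of the dienone).** Transfer of the sp3 CH2OH group may be slower than reduction or aromatization of the monoketal at 85 °C. The fallback moves the same hydroxymethyl-anion coupling one stage back, to the arene. It sets out from 4: Pd(PPh3)4-catalysed coupling with 6 in dioxane at 100 °C gives 5-(hydroxymethyl)-4-methoxy-2-[(2E,6E)-farnesyl]phenol F1. PhI(OAc)2 in MeOH at 0 °C then dearomatizes F1 directly, and the route is rejoined at 7.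

- **Step 6 (regio- and face-selective reduction).** Hydride may reach the C2 ketone or the wrong face. The fallback replaces boron delivery by a covalent silicon tether and sets out from 10. iPr2SiHCl/imidazole (CH2Cl2, 0 °C) gives (1R,6S)-4-{[(diisopropylsilyl)oxy]methyl}-1-[(2E,6E)-farnesyl]-7-oxabicyclo[4.1.0]hept-3-ene-2,5-dione F2. Catalytic Bu4NF (THF, −40 °C) triggers intramolecular hydrosilylation of the adjacent ketone, anti to the oxirane, to give the cyclic diisopropylsilylene ether of 12 F3. HF·pyridine (THF, 0 °C) then releases the diol, and the route is rejoined at 12.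

- **Step 7 (desymmetrizing acylation).** The catalyst may not distinguish the two anhydride carbonyls well enough. The fallback takes the side-chain stereocenter from the chiral pool and sets out from 12. Purchased (R)-mevalonolactone is opened with NaOH and the sodium salt is alkylated with allyl bromide (DMF, 0 °C) to give allyl (3R)-3,5-dihydroxy-3-methylpentanoate F4. TEMPO/PhI(OAc)2 (MeCN/water) oxidizes the primary alcohol to (3R)-3-hydroxy-3-methyl-5-oxo-5-(prop-2-en-1-yloxy)pentanoic acid F5. EDC·HCl with catalytic DMAP (CH2Cl2, 0 °C) esterifies the primary hydroxyl of 12 with F5 to give the allyl ester of 14 F6. Pd(PPh3)4/morpholine (THF, 0 °C) removes the allyl group, and the route is rejoined at 14.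

**Further compounds**
F1 | step 3 | 5-(hydroxymethyl)-4-methoxy-2-[(2E,6E)-farnesyl]phenol | CC(C)=CCC/C(C)=C/CC/C(C)=C/Cc1cc(OC)c(CO)cc1O
F2 | step 6 | (1R,6S)-4-{[(diisopropylsilyl)oxy]methyl}-1-[(2E,6E)-farnesyl]-7-oxabicyclo[4.1.0]hept-3-ene-2,5-dione | CC(C)=CCC/C(C)=C/CC/C(C)=C/C[C@@]12O[C@@H]1C(=O)C(CO[SiH](C(C)C)C(C)C)=CC2=O
F3 | step 6 | cyclic diisopropylsilylene ether of 12 (1,3-dioxa-2-silinane joining the primary and secondary oxygens) | CC(C)=CCC/C(C)=C/CC/C(C)=C/C[C@@]12O[C@@H]1[C@H](O[Si](C(C)C)(C(C)C)OC3)C3=CC2=O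
F4 | step 7 | allyl (3R)-3,5-dihydroxy-3-methylpentanoate | C=CCOC(=O)C[C@](C)(O)CCO
F5 | step 7 | (3R)-3-hydroxy-3-methyl-5-oxo-5-(prop-2-en-1-yloxy)pentanoic acid | C=CCOC(=O)C[C@](C)(O)CC(=O)O
F6 | step 7 | allyl ester of 14 at the terminal carboxyl | CC(C)=CCC/C(C)=C/CC/C(C)=C/C[C@@]12O[C@@H]1[C@H](O)C(COC(=O)C[C@@](C)(O)CC(=O)OCC=C)=CC2=O
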